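The whole plan rests on disconnecting C2–C3 and C4–C5, which opens rings A and B at once: with C1=C6 unsaturated and an acetyl group standing in for the C4 isopropyl, the trans ring fusion at C2–C3, with C4 next to it, is the signature of a [4+2] adduct. One intramolecular Diels–Alder reaction of a trienone from 2-deoxy-L-ribose forms both bonds, closes six-membered ring A and five-membered ring B together and sets C2, C3 and C4. Its precursor joins an (E)-methyl enone through C7–C8–C9, with O8 and O9 locked in a cis-acetonide, to an (E)-3-methylbuta-1,3-dienyl unit; the enone is unmasked last from an N-methoxy-N-methylamide. O9 later directs ring A oxygenation and is inverted on esterification.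

Key step: step 7

Remark: locants C1–C11 are those of the target (ring A: C1–C6 with C11 on C1; ring B: C2, C3, C7, C8, C9; C10 is the carbinol carbon on C7), α is the face of H-2 and β the face of H-3, and the ylides 3 and 6 and the acids 25 and 28 are taken to be purchased as single isomers.

Step 1
Reactants: 1 2-deoxy-L-ribose
Product: 2 3,4-O-isopropylidene-2-deoxy-L-ribopyranose (anomeric mixture)
Conditions: 2-methoxypropene, PPTS (cat.), DMF, 0 °C to rt
Reagents that add atoms: 2-methoxypropene, C=C(C)OC
Why: Acid-catalysed acetalisation (acetonide protection) with the enol ether ties up the cis-3,4-diol of the pyranose form under kinetic control and leaves the anomeric hydroxyl free, so the masked aldehyde stays available.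

Step 2
Reactants: 2 3,4-O-isopropylidene-2-deoxy-L-ribopyranose; 3 N-methoxy-N-methyl-2-(triphenylphosphoranylidene)acetamide
Product: 4 (E)-4-[(4R,5S)-5-(hydroxymethyl)-2,2-dimethyl-1,3-dioxolan-4-yl]-N-methoxy-N-methylbut-2-enamide
Conditions: PhCO2H (cat.), toluene, 80 °C
Reagents that add atoms: none
Why: Wittig olefination of the open hydroxy aldehyde form of the lactol with the amide-stabilised ylide gives the E alkene, and the unsaturated N-methoxy-N-methylamide is too weak a Michael acceptor for the released primary hydroxyl to add back, as it could to an enone.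

Step 3
Reactants: 4 (E)-hydroxy enamide
Product: 5 (E)-4-[(4R,5R)-5-formyl-2,2-dimethyl-1,3-dioxolan-4-yl]-N-methoxy-N-methylbut-2-enamide
Conditions: Dess–Martin periodinane, pyridine, CH2Cl2, 0 °C to rt
Reagents that add atoms: none
Why: Dess–Martin oxidation takes the primary alcohol to the aldehyde under buffered conditions that leave the acetonide, the enamide and the configuration of the α-alkoxy carbon untouched.

Step 4
Reactants: 5 dioxolane aldehyde; 6 2-(triphenylphosphoranylidene)propanal
Product: 7 (E)-N-methoxy-N-methyl-4-{(4R,5S)-2,2-dimethyl-5-[(E)-2-methyl-3-oxoprop-1-enyl]-1,3-dioxolan-4-yl}but-2-enamide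
Conditions: toluene, 70 °C
Reagents that add atoms: none
Why: Wittig olefination with the formyl-stabilised ylide is selective for the aldehyde, gives the (E)-2-methylenal under thermodynamic control and is not basic enough to epimerise the α-alkoxy centre, while the less electrophilic enal product does not react further.

Step 5
Reactants: 7 enal; 8 methyltriphenylphosphonium bromide
Product: 9 (E)-N-methoxy-N-methyl-4-{(4R,5S)-2,2-dimethyl-5-[(E)-2-methylbuta-1,3-dienyl]-1,3-dioxolan-4-yl}but-2-enamide
Conditions: KN(SiMe3)2, THF, 0 °C, then 7, −78 to 0 °C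
Reagents that add atoms: none
Why: Wittig methylenation with the non-stabilised ylide at low temperature attacks only the aldehyde, since the amide carbonyl is inert to phosphorus ylides, and completes the (E)-3-methyl-1,3-diene.

Step 6
Reactants: 9 dienyl enamide; 10 methylmagnesium bromide
Product: 11 (E)-5-{(4R,5S)-2,2-dimethyl-5-[(E)-2-methylbuta-1,3-dienyl]-1,3-dioxolan-4-yl}pent-3-en-2-one
Conditions: THF, −78 to 0 °C; aq. NH4Cl
Reagents that add atoms: none
Why: Weinreb ketone synthesis, in which chelation stops the Grignard addition to the N-methoxy-N-methylamide after one equivalent, unmasks the (E)-methyl enone last, when neither a free hydroxyl nor a strong base can attack it.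

Step 7
Reactants: 11 acetonide-protected dienyl enone
Product: 12 4β-acetyl-1-methyl-8α,9α-(isopropylidenedioxy)-trans-hydrind-1(6)-ene (H-2 α, H-3 β)
Conditions: Et2AlCl (1.2 equiv), CH2Cl2 (0.01 M), −78 to −20 °C; aq. NaHCO3
Reagents that add atoms: none
Why: Intramolecular Diels–Alder reaction: Et2AlCl bound to the enone oxygen lowers the dienophile LUMO and the diene C5=C6–C1=C2 adds suprafacially to C3=C4 in a concerted, asynchronous [4+2] cycloaddition in which C2–C3 bonding runs ahead of C4–C5, the closest known reaction type being the Lewis-acid-promoted cyclisation of (E,E)-nona-1,3,8-trienes with a terminal carbonyl group to trans-hydrindenes. Ring A closes as the new cyclohexene C1=C6, and ring B closes in the fused mode when the three-atom tether C9–C8–C7, already bent by the cis-dioxolane, is pulled in between C2 and C3. C2 is controlled by the C9 stereocentre, because 1,3-allylic strain with the C1 methyl keeps H-9 in the diene plane, so that the tethered dienophile can only reach the diene face on the side of C8 and O9 ends up anti to the new C2–C3 bond and cis to H-2. C3 is controlled by the endo position of the acetyl group, which puts the tether exo and makes H-2 and H-3 trans, and C4 by the E geometry of the enone, which is carried over suprafacially so that C7 and acetyl are trans. The step needs endo over exo selectivity and one diene face: the aluminium-bound enone secures the first, and the L-configured C9 together with the C1 methyl secures the second, at the price that O9 is α and must be inverted in step 19.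

Step 8
Reactants: 12 Diels–Alder adduct; 8 methyltriphenylphosphonium bromide
Product: 13 4β-isopropenyl-1-methyl-8α,9α-(isopropylidenedioxy)-trans-hydrind-1(6)-ene
Conditions: KN(SiMe3)2, THF, 0 °C, then 12, 0 °C to rt
Reagents that add atoms: none
Why: Wittig methylenation turns the methyl ketone into the isopropenyl group, and any enolisation towards C4 can only return the more stable equatorial 4β epimer, which is trans to C7.

Step 9
Reactants: 13 isopropenyl acetonide
Product: 14 4β-isopropyl-1-methyl-8α,9α-(isopropylidenedioxy)-trans-hydrind-1(6)-ene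
Conditions: H2 (1 atm), RhCl(PPh3)3 (cat.), toluene/EtOH, rt
Reagents that add atoms: none
Why: Homogeneous catalytic hydrogenation with RhCl(PPh3)3 reduces the unhindered 1,1-disubstituted alkene far faster than the trisubstituted C1=C6 alkene, giving the isopropyl group without a new stereocentre.

Step 10
Reactants: 14 isopropyl acetonide
Product: 15 4β-isopropyl-1-methyl-trans-hydrind-1(6)-ene-8α,9α-diol
Conditions: AcOH/H2O (4:1), 40 °C
Reagents that add atoms: none
Why: Acid-catalysed acetal hydrolysis frees the cis-8α,9α-diol under conditions too mild to shift the C1=C6 double bond.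

Step 11
Reactants: 15 ene diol
Product: 16 1α,6α-epoxy-4β-isopropyl-1β-methyl-trans-hydrindane-8α,9α-diol
Conditions: VO(acac)2 (cat.), t-BuOOH, CH2Cl2, 0 °C to rt
Reagents that add atoms: tert-butyl hydroperoxide, CC(C)(C)OO
Why: Hydroxyl-directed epoxidation, in which the vanadium alkoxide of the homoallylic 9α-hydroxyl delivers the peroxide oxygen to the α face of C1=C6, sets C1 and C6 with the epoxide oxygen syn to O9.

Step 12
Reactants: 16 epoxy diol
Product: 17 1α,6α-epoxy-9α-hydroxy-4β-isopropyl-1β-methyl-trans-hydrindan-8-one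
Conditions: dimethyldioxirane (1.2 equiv), acetone/CH2Cl2, 0 °C to rt
Reagents that add atoms: none
Why: Dioxirane oxidation of a secondary,secondary 1,2-diol stops at the α-hydroxy ketone without C–C cleavage, and oxygen insertion should take the exposed C8–H next to the C7 methylene because the C9–H is crowded by the syn 1β-methyl group and the ring fusion.

Step 13
Reactants: 17 epoxy α-ketol
Product: 18 1α,6α-epoxy-4β-isopropyl-1β-methyl-9α-(triethylsilyloxy)-trans-hydrindan-8-one
Conditions: Et3SiCl, imidazole, DMAP (cat.), DMF, 0 °C to rt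
Reagents that add atoms: chlorotriethylsilane, CC[Si](Cl)(CC)CC
Why: Silyl ether protection of the 9α-hydroxyl under weakly basic conditions blocks it for the enolate step without opening the epoxide or isomerising the α-ketol.

Step 14
Reactants: 18 9α-silyloxy ketone; 19 acetaldehyde
Product: 22 1α,6α-epoxy-7β-[(1S)-1-hydroxyethyl]-4β-isopropyl-1β-methyl-9α-(triethylsilyloxy)-trans-hydrindan-8-one, via lithium enolate 20 (not isolated), via titanium enolate 21 (not isolated)
Conditions: LiN(iPr)2, THF, −78 °C; ClTi(OiPr)3, −78 to −40 °C; 19, −78 °C; aq. NH4Cl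
Reagents that add atoms: none
Why: Directed aldol addition: kinetic deprotonation takes the C7 methylene and not the silyloxy-bearing C9, transmetallation to the triisopropoxytitanium enolate is chosen because such enolates of cyclic ketones give syn aldols whatever the enolate geometry, and acetaldehyde should add to the β face of C7, away from the axial hydrogens on C2 and C4 and towards the equatorial position, which sets C7 (β side chain) and C10 (S).

Step 15
Reactants: 22 aldol adduct
Product: 23 7β-[(1S)-1-(tert-butyldimethylsilyloxy)ethyl]-1α,6α-epoxy-4β-isopropyl-1β-methyl-9α-(triethylsilyloxy)-trans-hydrindan-8-one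
Conditions: t-BuMe2SiCl, imidazole, DMAP (cat.), DMF, rt
Reagents that add atoms: tert-butylchlorodimethylsilane, CC(C)(C)[Si](C)(C)Cl
Why: Silyl ether protection of the C10 hydroxyl with the chloride and imidazole, chosen over triflate reagents that could open the epoxide, masks the only hydroxyl that would compete in the two esterifications.

Step 16
Reactants: 23 bis-silyl epoxy ketone
Product: 24 7β-[(1S)-1-(tert-butyldimethylsilyloxy)ethyl]-6α-hydroxy-4β-isopropyl-1-methylene-9α-(triethylsilyloxy)-trans-hydrindan-8-one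
Conditions: Cp2TiCl2, Zn, THF, rt; then 23; aq. NaH2PO4
Reagents that add atoms: none
Why: Titanocene-mediated radical epoxide opening: Cp2TiCl (trivalent titanium) cleaves the C1–O bond at the tertiary carbon by single-electron transfer and a second equivalent removes a hydrogen atom from the least hindered β position, the methyl group, so that the C1=C11 methylene forms with the 6α oxygen left in place, under conditions that spare the ketone and both silyl ethers.

Step 17
Reactants: 24 6α-allylic alcohol; 25 (E)-3-methylpent-2-enoic acid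
Product: 26 7β-[(1S)-1-(tert-butyldimethylsilyloxy)ethyl]-4β-isopropyl-1-methylene-6α-[(E)-3-methylpent-2-enoyloxy]-9α-(triethylsilyloxy)-trans-hydrindan-8-one
Conditions: DCC, DMAP (cat.), CH2Cl2, 0 °C to rt
Reagents that add atoms: none
Why: Steglich esterification acylates the only free hydroxyl, the axial allylic 6α-OH, with retention at C6, and avoids the acid chloride and amine combination that could scramble the enoate geometry by way of a vinylketene.

Step 18
Reactants: 26 6α-enoate
Product: 27 7β-[(1S)-1-(tert-butyldimethylsilyloxy)ethyl]-9α-hydroxy-4β-isopropyl-1-methylene-6α-[(E)-3-methylpent-2-enoyloxy]-trans-hydrindan-8-one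
Conditions: PPTS, MeOH/CH2Cl2, 0 °C
Reagents that add atoms: none
Why: Acid-catalysed methanolysis (selective desilylation) removes the triethylsilyl ether far faster than the tert-butyldimethylsilyl ether and frees only the 9α-hydroxyl.

Step 19
Reactants: 27 9α-hydroxy ketone; 28 (R)-2-methylbutanoic acid
Product: 29 7β-[(1S)-1-(tert-butyldimethylsilyloxy)ethyl]-4β-isopropyl-1-methylene-9β-[(R)-2-methylbutanoyloxy]-6α-[(E)-3-methylpent-2-enoyloxy]-trans-hydrindan-8-one
Conditions: PPh3, DIAD, toluene, 0 °C to rt
Reagents that add atoms: none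
Why: Mitsunobu esterification activates the 9α oxygen as a phosphonium leaving group that the carboxylate displaces from the β face in an SN2 step, which inverts C9 to the 9β ester and leaves the α-carbon of the acid untouched.

Step 20
Reactants: 29 silyl-protected diester
Product: 30 CNP0224363.1
Conditions: HF·pyridine, pyridine, THF, 0 °C to rt
Reagents that add atoms: none
Why: Fluoride-induced desilylation under buffered, mildly acidic conditions releases the C10 hydroxyl without retro-aldol cleavage, β-elimination, epimerisation at C7 or C9, or acyl migration.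

Compound list
1 | 2-deoxy-L-ribose | O=CC[C@@H](O)[C@@H](O)CO | starting material
2 | 3,4-O-isopropylidene-2-deoxy-L-ribopyranose (anomeric mixture) | OC1C[C@H]2OC(C)(C)O[C@H]2CO1 | intermediate
3 | N-methoxy-N-methyl-2-(triphenylphosphoranylidene)acetamide | CON(C)C(=O)C=P(c1ccccc1)(c1ccccc1)c1ccccc1 | starting material
4 | (E)-4-[(4R,5S)-5-(hydroxymethyl)-2,2-dimethyl-1,3-dioxolan-4-yl]-N-methoxy-N-methylbut-2-enamide | OC[C@@H]1OC(C)(C)O[C@@H]1C/C=C/C(=O)N(C)OC | intermediate
5 | (E)-4-[(4R,5R)-5-formyl-2,2-dimethyl-1,3-dioxolan-4-yl]-N-methoxy-N-methylbut-2-enamide | O=C[C@@H]1OC(C)(C)O[C@@H]1C/C=C/C(=O)N(C)OC | intermediate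
6 | 2-(triphenylphosphoranylidene)propanal | CC(C=O)=P(c1ccccc1)(c1ccccc1)c1ccccc1 | starting material
7 | (E)-N-methoxy-N-methyl-4-{(4R,5S)-2,2-dimethyl-5-[(E)-2-methyl-3-oxoprop-1-enyl]-1,3-dioxolan-4-yl}but-2-enamide | O=C/C(C)=C/[C@@H]1OC(C)(C)O[C@@H]1C/C=C/C(=O)N(C)OC | intermediate
8 | methyltriphenylphosphonium bromide | C[P+](c1ccccc1)(c1ccccc1)c1ccccc1.[Br-] | starting material
9 | (E)-N-methoxy-N-methyl-4-{(4R,5S)-2,2-dimethyl-5-[(E)-2-methylbuta-1,3-dienyl]-1,3-dioxolan-4-yl}but-2-enamide | C=C/C(C)=C/[C@@H]1OC(C)(C)O[C@@H]1C/C=C/C(=O)N(C)OC | intermediate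
10 | methylmagnesium bromide | C[Mg]Br | starting material
11 | (E)-5-{(4R,5S)-2,2-dimethyl-5-[(E)-2-methylbuta-1,3-dienyl]-1,3-dioxolan-4-yl}pent-3-en-2-one | C=C/C(C)=C/[C@@H]1OC(C)(C)O[C@@H]1C/C=C/C(C)=O | intermediate
12 | 4β-acetyl-1-methyl-8α,9α-(isopropylidenedioxy)-trans-hydrind-1(6)-ene | CC=1[C@@H]2[C@H](C[C@H]3OC(C)(C)O[C@H]32)[C@@H](C(C)=O)CC=1 | intermediate
13 | 4β-isopropenyl-1-methyl-8α,9α-(isopropylidenedioxy)-trans-hydrind-1(6)-ene | CC=1[C@@H]2[C@H](C[C@H]3OC(C)(C)O[C@H]32)[C@@H](C(C)=C)CC=1 | intermediate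
14 | 4β-isopropyl-1-methyl-8α,9α-(isopropylidenedioxy)-trans-hydrind-1(6)-ene | CC=1[C@@H]2[C@H](C[C@H]3OC(C)(C)O[C@H]32)[C@@H](C(C)C)CC=1 | intermediate
15 | 4β-isopropyl-1-methyl-trans-hydrind-1(6)-ene-8α,9α-diol | CC=1[C@@H]2[C@H](C[C@@H](O)[C@H]2O)[C@@H](C(C)C)CC=1 | intermediate
16 | 1α,6α-epoxy-4β-isopropyl-1β-methyl-trans-hydrindane-8α,9α-diol | C[C@@]1(O3)[C@@H]2[C@H](C[C@@H](O)[C@H]2O)[C@@H](C(C)C)C[C@@H]13 | intermediate
17 | 1α,6α-epoxy-9α-hydroxy-4β-isopropyl-1β-methyl-trans-hydrindan-8-one | C[C@@]1(O3)[C@@H]2[C@H](CC(=O)[C@H]2O)[C@@H](C(C)C)C[C@@H]13 | intermediate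
18 | 1α,6α-epoxy-4β-isopropyl-1β-methyl-9α-(triethylsilyloxy)-trans-hydrindan-8-one | C[C@@]1(O3)[C@@H]2[C@H](CC(=O)[C@H]2O[Si](CC)(CC)CC)[C@@H](C(C)C)C[C@@H]13 | intermediate
19 | acetaldehyde | CC=O | starting material
20 | lithium C7=C8 enolate of 18 | C[C@@]1(O3)[C@@H]2[C@H](C=C(O[Li])[C@H]2O[Si](CC)(CC)CC)[C@@H](C(C)C)C[C@@H]13 | intermediate (not isolated)
21 | triisopropoxytitanium C7=C8 enolate of 18 | C[C@@]1(O3)[C@@H]2[C@H](C=C(O[Ti](OC(C)C)(OC(C)C)OC(C)C)[C@H]2O[Si](CC)(CC)CC)[C@@H](C(C)C)C[C@@H]13 | intermediate (not isolated)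
22 | 1α,6α-epoxy-7β-[(1S)-1-hydroxyethyl]-4β-isopropyl-1β-methyl-9α-(triethylsilyloxy)-trans-hydrindan-8-one | C[C@@]1(O3)[C@@H]2[C@H]([C@H]([C@H](C)O)C(=O)[C@H]2O[Si](CC)(CC)CC)[C@@H](C(C)C)C[C@@H]13 | intermediate
23 | 7β-[(1S)-1-(tert-butyldimethylsilyloxy)ethyl]-1α,6α-epoxy-4β-isopropyl-1β-methyl-9α-(triethylsilyloxy)-trans-hydrindan-8-one | C[C@@]1(O3)[C@@H]2[C@H]([C@H]([C@H](C)O[Si](C)(C)C(C)(C)C)C(=O)[C@H]2O[Si](CC)(CC)CC)[C@@H](C(C)C)C[C@@H]13 | intermediate
24 | 7β-[(1S)-1-(tert-butyldimethylsilyloxy)ethyl]-6α-hydroxy-4β-isopropyl-1-methylene-9α-(triethylsilyloxy)-trans-hydrindan-8-one | C=C1[C@@H]2[C@H]([C@H]([C@H](C)O[Si](C)(C)C(C)(C)C)C(=O)[C@H]2O[Si](CC)(CC)CC)[C@@H](C(C)C)C[C@@H]1O | intermediate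
25 | (E)-3-methylpent-2-enoic acid | CC/C(C)=C/C(=O)O | starting material
26 | 7β-[(1S)-1-(tert-butyldimethylsilyloxy)ethyl]-4β-isopropyl-1-methylene-6α-[(E)-3-methylpent-2-enoyloxy]-9α-(triethylsilyloxy)-trans-hydrindan-8-one | C=C1[C@@H]2[C@H]([C@H]([C@H](C)O[Si](C)(C)C(C)(C)C)C(=O)[C@H]2O[Si](CC)(CC)CC)[C@@H](C(C)C)C[C@@H]1OC(=O)/C=C(\C)CC | intermediate
27 | 7β-[(1S)-1-(tert-butyldimethylsilyloxy)ethyl]-9α-hydroxy-4β-isopropyl-1-methylene-6α-[(E)-3-methylpent-2-enoyloxy]-trans-hydrindan-8-one | C=C1[C@@H]2[C@H]([C@H]([C@H](C)O[Si](C)(C)C(C)(C)C)C(=O)[C@H]2O)[C@@H](C(C)C)C[C@@H]1OC(=O)/C=C(\C)CC | intermediate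
28 | (R)-2-methylbutanoic acid | CC[C@@H](C)C(=O)O | starting material
29 | 7β-[(1S)-1-(tert-butyldimethylsilyloxy)ethyl]-4β-isopropyl-1-methylene-9β-[(R)-2-methylbutanoyloxy]-6α-[(E)-3-methylpent-2-enoyloxy]-trans-hydrindan-8-one | C=C1[C@@H]2[C@H]([C@H]([C@H](C)O[Si](C)(C)C(C)(C)C)C(=O)[C@@H]2OC(=O)[C@H](C)CC)[C@@H](C(C)C)C[C@@H]1OC(=O)/C=C(\C)CC | intermediate
30 | CNP0224363.1: 7β-[(1S)-1-hydroxyethyl]-4β-isopropyl-1-methylene-9β-[(R)-2-methylbutanoyloxy]-6α-[(E)-3-methylpent-2-enoyloxy]-trans-hydrindan-8-one | C=C1[C@@H]2[C@H]([C@H]([C@H](C)O)C(=O)[C@@H]2OC(=O)[C@H](C)CC)[C@@H](C(C)C)C[C@@H]1OC(=O)/C=C(\C)CC | target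

Total step count: 20. Longest linear sequence: 20 steps (1 to 30); every other component is purchased.

Steps most likely to fail

Step 7 (key step). The Lewis acid may ionise the dienylic C9–O bond of the acetonide, or the cyclisation may show too little endo or facial preference. The fallback moves the cycloaddition one stage back, so that the dienophile is activated by two-point binding instead of through a free ketone. Setting out from 9, Me2AlCl (CH2Cl2, −40 to 0 °C) would chelate the N-methoxy-N-methylamide and should give the bicyclic amide 4β-(N-methoxy-N-methylcarbamoyl)-1-methyl-8α,9α-(isopropylidenedioxy)-trans-hydrind-1(6)-ene F1. MeMgBr (THF, 0 °C) would then convert it into 12, where the route is rejoined.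

Step 12. Oxygen insertion may occur at the C9 carbinol C–H instead of C8, or the α-ketol may be oxidised further. The fallback tells the two hydroxyls apart by a protecting-group relay. Setting out from 16, acetylation of the less hindered 8α-hydroxyl (AcCl, 2,4,6-collidine, CH2Cl2, −78 °C) would give the 8α-acetate F2. Silylation (Et3SiCl, imidazole, DMF) would give the 8α-acetoxy 9α-triethylsilyl ether F3. Reductive removal of the acetate (iBu2AlH, CH2Cl2, −78 °C) would give the 8α-alcohol F4, and Dess–Martin oxidation of the latter would return to 18.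

Step 19. Displacement at the pseudo-equatorial 9α position may be slow, so that elimination towards C2 or acylation with retention takes over. The fallback separates activation from displacement. Setting out from 27, Tf2O and pyridine (CH2Cl2, −40 °C) would give the 9α-triflate F5. Cesium (R)-2-methylbutanoate F6 (from 28 and Cs2CO3; 18-crown-6, toluene, 0 °C to rt) would displace it with inversion to give 29, where the route is rejoined.

Further compounds
F1 | step 7 | 4β-(N-methoxy-N-methylcarbamoyl)-1-methyl-8α,9α-(isopropylidenedioxy)-trans-hydrind-1(6)-ene | CC=1[C@@H]2[C@H](C[C@H]3OC(C)(C)O[C@H]32)[C@@H](C(=O)N(C)OC)CC=1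
F2 | step 12 | 8α-acetoxy-1α,6α-epoxy-4β-isopropyl-1β-methyl-trans-hydrindan-9α-ol | C[C@@]1(O3)[C@@H]2[C@H](C[C@@H](OC(C)=O)[C@H]2O)[C@@H](C(C)C)C[C@@H]13
F3 | step 12 | 8α-acetoxy-1α,6α-epoxy-4β-isopropyl-1β-methyl-9α-(triethylsilyloxy)-trans-hydrindane | C[C@@]1(O3)[C@@H]2[C@H](C[C@@H](OC(C)=O)[C@H]2O[Si](CC)(CC)CC)[C@@H](C(C)C)C[C@@H]13
F4 | step 12 | 1α,6α-epoxy-4β-isopropyl-1β-methyl-9α-(triethylsilyloxy)-trans-hydrindan-8α-ol | C[C@@]1(O3)[C@@H]2[C@H](C[C@@H](O)[C@H]2O[Si](CC)(CC)CC)[C@@H](C(C)C)C[C@@H]13
F5 | step 19 | 9α-trifluoromethanesulfonate of 27 | C=C1[C@@H]2[C@H]([C@H]([C@H](C)O[Si](C)(C)C(C)(C)C)C(=O)[C@H]2OS(=O)(=O)C(F)(F)F)[C@@H](C(C)C)C[C@@H]1OC(=O)/C=C(\C)CC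
F6 | step 19 | cesium (R)-2-methylbutanoate | CC[C@@H](C)C(=O)[O-].[Cs+]
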